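**Plan**
Retrosynthesis: the helper groups are put back first. These are two O-benzyl ethers on the catechol, a menthyloxy group on C5, and two phenylsulfanyl groups on the benzylic carbon at C4. The lactone is then cut at two bonds at once, C3–CH2(3,4-dimethoxyphenyl) and C4–C(benzylic), which leaves a butenolide, a benzylic carbanion and a benzylic bromide.
Enabling feature: in the ring O1–C2(=O)–C3–C4–C5 the two benzyl-bearing carbons are the α (C3) and β (C4) positions of the lactone carbonyl. A C3=C4 butenolide is therefore an acceptor at C4 and then, as its enolate, a donor at C3. C5, the O-bound CH2 next to C4, can be held at the acetal level and carry a chiral alkoxy group.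
Forward order: the five-membered ring comes ready-made from furfural (steps 1–2), and the three components are joined around C3/C4 in one flask (step 5). Sulfur (step 6), the C5 auxiliary (step 7, ring opened and reclosed) and the benzyl ethers (step 8) are then removed.
Stereochemistry: (−)-menthol fixes C5 (R) by crystallisation. C5 sends the carbanion anti to set C4 (R), and the C4 group sends the bromide anti to set C3 (R). C5 is finally reduced to CH2.

Key step: step 5

Remark: the target SMILES is read as the (3R,4R)-trans-lactone, and the lactone numbering O1, C2(=O), C3, C4, C5 is used throughout.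

**Step 1**
Reactants: 1 furfural
Product: 3 5-hydroxy-2(5H)-furanone, via furfural endoperoxide 2 (not isolated)
Conditions: O2, rose bengal (cat.), hν (visible), MeOH, rt
Reagents that add atoms: oxygen, O=O
Why: Dye-sensitised singlet-oxygen [4+2] cycloaddition to the furan gives endoperoxide 2, whose formyl group is attacked by methanol so that the formyl carbon leaves as its methyl ester and the O–O bond breaks to the γ-hydroxybutenolide (furfural photooxygenation).

**Step 2**
Reactants: 3 5-hydroxy-2(5H)-furanone; 4 (−)-menthol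
Product: 5 (5R)-5-[(1R,2S,5R)-menthyloxy]-2(5H)-furanone
Conditions: p-TsOH·H2O (cat.), toluene, reflux, Dean–Stark; crystallisation from petroleum ether, mother liquor re-equilibrated with cat. p-TsOH and recrystallised
Reagents that add atoms: none
Why: Acid-catalysed acetalisation of the cyclic hemiacetal (pseudo-ester formation) gives both C5 epimers, which interconvert under the acid, and the 5R epimer is the one that crystallises, so C5 is fixed by crystallisation against the three fixed menthyl centres.

**Step 3**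
Reactants: 6 3,4-bis(benzyloxy)benzaldehyde
Product: 7 1,2-bis(benzyloxy)-4-[bis(phenylsulfanyl)methyl]benzene
Conditions: PhSH (2.1 equiv), p-TsOH·H2O (cat.), toluene, reflux, Dean–Stark
Reagents that add atoms: thiophenol, Sc1ccccc1
Why: Brønsted-acid dithioacetalisation of an electron-rich aromatic aldehyde runs through the aryl-stabilised thionium ion, and aryl benzyl ethers tolerate the catalytic acid.

**Step 4**
Reactants: 8 3,4-dimethoxybenzyl alcohol
Product: 9 3,4-dimethoxybenzyl bromide
Conditions: PBr3 (0.4 equiv), Et2O, 0 °C; used at once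
Reagents that add atoms: phosphorus tribromide, BrP(Br)Br
Why: Bromide displaces the activated phosphite ester (alcohol-to-bromide conversion with PBr3), and the labile electron-rich benzylic bromide is prepared fresh for step 5.

**Step 5**
Reactants: 7 1,2-bis(benzyloxy)-4-[bis(phenylsulfanyl)methyl]benzene; 5 (5R)-5-menthyloxy-2(5H)-furanone; 9 3,4-dimethoxybenzyl bromide
Product: 12 (3R,4R,5R)-4-{[3,4-bis(benzyloxy)phenyl]bis(phenylsulfanyl)methyl}-3-(3,4-dimethoxybenzyl)-5-menthyloxydihydrofuran-2(3H)-one, via lithiated dithioacetal 10 (not isolated), via lithium enolate 11 (not isolated)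
Conditions: 7, n-BuLi (1.0 equiv), THF, −78 °C; 5 in THF, −78 °C; then 9, DMPU, −78 °C to rt; aq NH4Cl
Reagents that add atoms: n-butyllithium, [Li]CCCC (supplies the lithium of 10 and 11 only; no atom of it remains in 12)
Why: n-BuLi removes the benzylic proton of 7, which is stabilised by two sulfur atoms and the arene; the soft, hindered carbanion 10 adds 1,4 to butenolide 5, and the lactone enolate 11 is alkylated at C3 by bromide 9 in an SN2 step, so two C–C bonds and two stereocentres arise in one flask. The closest known reaction type is the tandem conjugate addition–enolate alkylation (three-component coupling) of lithiated aryl dithioacetals, γ-alkoxybutenolides and benzylic halides. No ring is closed, since the lactone ring is brought in intact by 5. C4 is controlled by the C5 menthyloxy group, which shields one face of the flat butenolide so that 10 enters anti to it (4,5-trans), and C3 is controlled by the very large C4 bis(phenylsulfanyl)benzyl group, which sends 9 to the opposite enolate face (3,4-trans); with the 5R acetal this corresponds to 3R,4R. The step needs 1,4- over 1,2-addition (secured by the delocalised, bulky carbanion at −78 °C), C-monoalkylation (soft benzylic bromide, DMPU, and a crowded tertiary C3 after the first alkylation), and alkylation faster than retro-Michael loss of 10 (reactive electron-rich bromide added cold).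

**Step 6**
Reactants: 12 three-component adduct
Product: 13 (3R,4R,5R)-4-[3,4-bis(benzyloxy)benzyl]-3-(3,4-dimethoxybenzyl)-5-menthyloxydihydrofuran-2(3H)-one
Conditions: Raney Ni (W-2, excess, pre-refluxed in acetone), THF/EtOH, rt to 40 °C
Reagents that add atoms: none
Why: Raney Ni reductive desulfurisation of the benzylic dithioacetal replaces both C–S bonds by C–H without touching C3, C4 or C5; the acetone-deactivated metal is chosen to spare the aryl benzyl ethers, and sulfur is removed before step 7 because a C5 aldehyde β to C–SPh would lose thiophenolate by E1cB.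

**Step 7**
Reactants: 13 desulfurised menthyloxy lactone
Product: 16 (3R,4R)-4-[3,4-bis(benzyloxy)benzyl]-3-(3,4-dimethoxybenzyl)dihydrofuran-2(3H)-one, via formyl carboxylate 14 (not isolated), via hydroxy carboxylate 15 (not isolated)
Conditions: NaBH4, KOH, EtOH/H2O, 0 °C to rt; then 2 M HCl to pH 1, rt
Reagents that add atoms: potassium hydroxide, [K+].[OH-] (potassium and one carboxylate oxygen of 14 and 15; after ring closure one of the two equivalent carboxyl oxygens stays as the lactone carbonyl oxygen)
Why: Hydroxide opens the pseudo-ester, the freed hemiacetal expels menthol to give aldehyde 14, borohydride already present reduces it to 15 before C4 can epimerise, and acid recloses the γ-lactone (5-exo-trig), so this saponification–reduction–lactonisation of a γ-alkoxylactone erases the C5 stereocentre and leaves C3 and C4 untouched.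

**Step 8**
Reactants: 16 dibenzyl ether lactone
Product: 17 (3R,4R)-4-(3,4-dihydroxybenzyl)-3-(3,4-dimethoxybenzyl)dihydrofuran-2(3H)-one (target)
Conditions: H2 (1 atm), Pd/C (10 wt %), EtOAc/EtOH, rt; filtration under argon
Reagents that add atoms: none
Why: Catalytic hydrogenolysis cleaves the two aryl benzyl ethers, no other C–O bond is benzylic, and the neutral reducing medium leaves the trans stereocentres alone and protects the catechol from oxidation.

**Compound list**
1 | furfural (furan-2-carbaldehyde) | O=Cc1ccco1 | starting material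
2 | furfural endoperoxide, 2,3,7-trioxabicyclo[2.2.1]hept-5-ene-1-carbaldehyde (racemic) | O=CC12C=CC(OO1)O2 | intermediate
3 | 5-hydroxy-2(5H)-furanone (racemic hemiacetal) | O=C1C=CC(O)O1 | intermediate
4 | (−)-menthol, (1R,2S,5R)-2-isopropyl-5-methylcyclohexanol | CC(C)[C@@H]1CC[C@@H](C)C[C@H]1O | starting material
5 | (5R)-5-[(1R,2S,5R)-menthyloxy]-2(5H)-furanone | O=C1C=C[C@H](O[C@@H]2C[C@H](C)CC[C@H]2C(C)C)O1 | intermediate
6 | 3,4-bis(benzyloxy)benzaldehyde | O=Cc1ccc(OCc2ccccc2)c(OCc2ccccc2)c1 | starting material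
7 | 1,2-bis(benzyloxy)-4-[bis(phenylsulfanyl)methyl]benzene | C(Sc1ccccc1)(Sc1ccccc1)c1ccc(OCc2ccccc2)c(OCc2ccccc2)c1 | intermediate
8 | 3,4-dimethoxybenzyl alcohol | COc1ccc(CO)cc1OC | starting material
9 | 3,4-dimethoxybenzyl bromide | COc1ccc(CBr)cc1OC | intermediate
10 | [3,4-bis(benzyloxy)phenyl]bis(phenylsulfanyl)methyllithium | [Li]C(Sc1ccccc1)(Sc1ccccc1)c1ccc(OCc2ccccc2)c(OCc2ccccc2)c1 | intermediate
11 | lithium (4R,5R)-4-{[3,4-bis(benzyloxy)phenyl]bis(phenylsulfanyl)methyl}-5-menthyloxy-4,5-dihydrofuran-2-olate | [Li]OC1=C[C@@H](C(Sc2ccccc2)(Sc2ccccc2)c2ccc(OCc3ccccc3)c(OCc3ccccc3)c2)[C@H](O[C@@H]2C[C@H](C)CC[C@H]2C(C)C)O1 | intermediate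
12 | (3R,4R,5R)-4-{[3,4-bis(benzyloxy)phenyl]bis(phenylsulfanyl)methyl}-3-(3,4-dimethoxybenzyl)-5-[(1R,2S,5R)-menthyloxy]dihydrofuran-2(3H)-one (3,4-trans, 4,5-trans) | COc1ccc(C[C@H]2C(=O)O[C@@H](O[C@@H]3C[C@H](C)CC[C@H]3C(C)C)[C@@H]2C(Sc2ccccc2)(Sc2ccccc2)c2ccc(OCc3ccccc3)c(OCc3ccccc3)c2)cc1OC | intermediate
13 | (3R,4R,5R)-4-[3,4-bis(benzyloxy)benzyl]-3-(3,4-dimethoxybenzyl)-5-[(1R,2S,5R)-menthyloxy]dihydrofuran-2(3H)-one | COc1ccc(C[C@H]2C(=O)O[C@@H](O[C@@H]3C[C@H](C)CC[C@H]3C(C)C)[C@@H]2Cc2ccc(OCc3ccccc3)c(OCc3ccccc3)c2)cc1OC | intermediate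
14 | potassium (2R,3R)-3-[3,4-bis(benzyloxy)benzyl]-2-(3,4-dimethoxybenzyl)-4-oxobutanoate | [K+].COc1ccc(C[C@@H](C(=O)[O-])[C@H](C=O)Cc2ccc(OCc3ccccc3)c(OCc3ccccc3)c2)cc1OC | intermediate
15 | potassium (2R,3R)-3-[3,4-bis(benzyloxy)benzyl]-2-(3,4-dimethoxybenzyl)-4-hydroxybutanoate | [K+].COc1ccc(C[C@@H](C(=O)[O-])[C@H](CO)Cc2ccc(OCc3ccccc3)c(OCc3ccccc3)c2)cc1OC | intermediate
16 | (3R,4R)-4-[3,4-bis(benzyloxy)benzyl]-3-(3,4-dimethoxybenzyl)dihydrofuran-2(3H)-one | COc1ccc(C[C@H]2C(=O)OC[C@@H]2Cc2ccc(OCc3ccccc3)c(OCc3ccccc3)c2)cc1OC | intermediate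
17 | (3R,4R)-4-(3,4-dihydroxybenzyl)-3-(3,4-dimethoxybenzyl)dihydrofuran-2(3H)-one | COc1ccc(C[C@H]2C(=O)OC[C@@H]2Cc2ccc(O)c(O)c2)cc1OC | target

**Total step count:** 8. **Longest linear sequence:** 6 (steps 1, 2, 5, 6, 7, 8).

**Steps most likely to fail**

Step 5. On warming, the conjugate addition may reverse (retro-Michael loss of the stabilised carbanion), or proton transfer may consume the enolate before the alkylation is complete. The 3,4-trans selectivity may also erode. The fallback sets out from 7 and 5 and comes back at 13.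
- Enolate 11 is made as before but quenched cold with aq NH4Cl to give the (4R,5R)-4-{[3,4-bis(benzyloxy)phenyl]bis(phenylsulfanyl)methyl}-5-menthyloxylactone F1.
- Deactivated Raney Ni removes sulfur to give the (4R,5R)-4-[3,4-bis(benzyloxy)benzyl]-5-menthyloxylactone F2, which no longer holds a group that can leave as a carbanion.
- LiN(i-Pr)2 in THF at −78 °C forms the lithium enolate of the desulfurised lactone F3, and 9 alkylates it anti to the C4 benzyl group. This is the classical trans-selective alkylation of a β-benzylbutyrolactone enolate, and it gives 13.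

Step 6. The aryl benzyl ethers may be partly hydrogenolysed while sulfur is stripped, or the second C–S bond may be removed incompletely, so that a mixture results. The fallback sets out from 12 and comes back at 17, with the order of deprotection changed.
- Active W-2 Raney Ni in refluxing EtOH under H2 is used on purpose to remove both sulfur groups and both benzyl groups. This gives the (3R,4R,5R)-4-(3,4-dihydroxybenzyl)-3-(3,4-dimethoxybenzyl)-5-menthyloxylactone F4.
- Degassed NaBH4/KOH/EtOH under argon keeps the catecholate reduced. It leads through the ring-opened formyl acid F5 and the ring-opened hydroxy acid F6, both present as salts in the flask.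
- Acidification with HCl closes the lactone to 17 directly.

Step 7. The transient enolisable aldehyde may epimerise at C4 in strong base, or the crowded pseudo-ester may open sluggishly. The fallback sets out from 13 and comes back at 16.
- The acetal is hydrolysed under acid instead (2 M HCl/dioxane, 60 °C) to the (3R,4R)-5-hydroxylactone (pseudo-acid, C5 epimers) F7.
- F7 is reduced near neutrality (NaBH4, NaHCO3, EtOH/H2O, 0 °C) through its open aldehyde form to the (2R,3R)-hydroxy acid F8.
- Acidification lactonises F8 to 16.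

**Further compounds**
F1 | step 5 | (4R,5R)-4-{[3,4-bis(benzyloxy)phenyl]bis(phenylsulfanyl)methyl}-5-[(1R,2S,5R)-menthyloxy]dihydrofuran-2(3H)-one | O=C1C[C@@H](C(Sc2ccccc2)(Sc2ccccc2)c2ccc(OCc3ccccc3)c(OCc3ccccc3)c2)[C@H](O[C@@H]2C[C@H](C)CC[C@H]2C(C)C)O1
F2 | step 5 | (4R,5R)-4-[3,4-bis(benzyloxy)benzyl]-5-[(1R,2S,5R)-menthyloxy]dihydrofuran-2(3H)-one | O=C1C[C@@H](Cc2ccc(OCc3ccccc3)c(OCc3ccccc3)c2)[C@H](O[C@@H]2C[C@H](C)CC[C@H]2C(C)C)O1
F3 | step 5 | lithium (4R,5R)-4-[3,4-bis(benzyloxy)benzyl]-5-menthyloxy-4,5-dihydrofuran-2-olate | [Li]OC1=C[C@@H](Cc2ccc(OCc3ccccc3)c(OCc3ccccc3)c2)[C@H](O[C@@H]2C[C@H](C)CC[C@H]2C(C)C)O1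
F4 | step 6 | (3R,4R,5R)-4-(3,4-dihydroxybenzyl)-3-(3,4-dimethoxybenzyl)-5-[(1R,2S,5R)-menthyloxy]dihydrofuran-2(3H)-one | COc1ccc(C[C@H]2C(=O)O[C@@H](O[C@@H]3C[C@H](C)CC[C@H]3C(C)C)[C@@H]2Cc2ccc(O)c(O)c2)cc1OC
F5 | step 6 | (2R,3R)-3-(3,4-dihydroxybenzyl)-2-(3,4-dimethoxybenzyl)-4-oxobutanoic acid | COc1ccc(C[C@@H](C(=O)O)[C@H](C=O)Cc2ccc(O)c(O)c2)cc1OC
F6 | step 6 | (2R,3R)-3-(3,4-dihydroxybenzyl)-2-(3,4-dimethoxybenzyl)-4-hydroxybutanoic acid | COc1ccc(C[C@@H](C(=O)O)[C@H](CO)Cc2ccc(O)c(O)c2)cc1OC
F7 | step 7 | (3R,4R)-4-[3,4-bis(benzyloxy)benzyl]-3-(3,4-dimethoxybenzyl)-5-hydroxydihydrofuran-2(3H)-one (C5 epimers) | COc1ccc(C[C@H]2C(=O)OC(O)[C@@H]2Cc2ccc(OCc3ccccc3)c(OCc3ccccc3)c2)cc1OC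
F8 | step 7 | (2R,3R)-3-[3,4-bis(benzyloxy)benzyl]-2-(3,4-dimethoxybenzyl)-4-hydroxybutanoic acid | COc1ccc(C[C@@H](C(=O)O)[C@H](CO)Cc2ccc(OCc3ccccc3)c(OCc3ccccc3)c2)cc1OC
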